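A direct plan would start from 2-geranylphloroglucinol A1, dearomatise A1 by Michael addition to a vinyl ketone to the achiral trione A2, close ring A by a proline-mediated aldol to ketol A3, turn the ring A ketone into the C6-methyl alkene, prenylate C2, oxidise C4, and close rings B and C by a Prins/etherification of the enolised trione A4; it would need some fourteen linear steps.
Its weakest steps would be:
(a) the desymmetrising aldol A2 to A3, which would have to set C8a, C4a and C5 on an acidic, largely ionised trione whose acceptor carbonyl is part of a vinylogous acid; the ketol could revert or dehydrate, and nothing in the substrate secures the choice between the two ring carbonyls;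
(b) the change of C6=O into C6–CH3 with the C6=C7 bond: five operations (enol ether, silyl ether, enol triflate, methyl coupling, hydrolysis) that would build one C–C bond and expose a β-silyloxy ketone to strong base;
(c) the end game: the oxidation level of C4 would be corrected by a trianion hydroxylation and a second oxidation, and the one untested reaction (Lewis acid on A4, a free enol beside a prenyl group that can also close a pyran) would come last, on the most valuable material.

**Retrosynthetic overview**
- Feature used: C5–C8 of ring A with the C6 methyl, and C1′–C3′ with the gem-dimethyl group of rings B and C, are the intact ten-carbon chain of (E)-β-ocimene; ring D is an oxidised 2-geranyl-4-prenylphloroglucinol.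
- Key disconnection: C8a–C8 and C4a–C5 (Diels–Alder of the ocimene diene with the C4a=C8a bond of a hexasubstituted 1,4-benzoquinone), then C4–C2′ and O–C3′ (Prins closure onto the quinone carbonyl C4, capture by the C3 oxygen) in the same flask. Three rings and all five stereocentres come from a flat, achiral quinone.
- Ring order: D from 5-methoxyresorcinol (two directed metalations, arene oxidation), then A, B and C in one operation. This is the same sequence D, A, B, C as in the direct plan; the difference is that ring A closes by cycloaddition and no bicyclic A/D intermediate is isolated or carried.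
- The two enol oxygens of the quinone are told apart from the start (C3–OMe from the starting material, C4a–OAc). This directs the diene to the geranyl-bearing double bond and keeps the C3 enol masked beside the prenyl group until ring C closes.
- Avoided by design: no desymmetrising aldol (one suprafacial cycloaddition sets C8a, C4a, C5), no ketone-to-methylalkene detour (methyl and alkene come with the diene), no late oxidation at C4 (it is a quinone carbonyl).

Key step: step 7

Locants (used throughout): ring D is C1(=O), C2, C3, C4, C4a, C8a; ring A is C4a, C5, C6 (methyl), C7, C8, C8a; C1′ (CH2), C2′ (CH) and C3′ (CMe2) complete rings B and C. Geranyl = (2E)-3,7-dimethylocta-2,6-dien-1-yl; prenyl = 3-methylbut-2-en-1-yl.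
Assumption: the sense of facial selection of the complex of Sc(OTf)3 with 2,6-bis[(4S)-4-isopropyl-4,5-dihydrooxazol-2-yl]pyridine on quinone 11 is not known; the (S,S)-ligand is written, and its mirror image would be taken if it should favour the mirror-image adduct.

Step 1
Reactants: 1 5-methoxyresorcinol
Product: 2 1-methoxy-3,5-bis(methoxymethoxy)benzene
Conditions: MeOCH2Cl (2.4 equiv), iPr2NEt (3 equiv), CH2Cl2, 0 °C to rt
Reagents that add atoms: chloromethyl methyl ether, COCCl
Why: O-alkylation of both phenols gives the bis(methoxymethyl) ether, whose acetal oxygens are the directing groups for the two ring metalations that follow.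

Step 2
Reactants: 2 1-methoxy-3,5-bis(methoxymethoxy)benzene; 3 geranyl bromide
Product: 5 2-geranyl-5-methoxy-1,3-bis(methoxymethoxy)benzene, via aryllithium 4 (not isolated)
Conditions: n-BuLi (1.1 equiv), THF, 0 °C; then CuI (10 mol %), 3 (1.2 equiv), −78 °C to rt
Reagents that add atoms: none
Why: directed ortho-metalation should take the ring carbon flanked by both methoxymethoxy groups, and copper-assisted SN2 alkylation of the aryl anion with the allylic bromide keeps the (E)-alkene; no stereocentre is formed.

Step 3
Reactants: 5 2-geranyl-5-methoxy-1,3-bis(methoxymethoxy)benzene; 6 prenyl bromide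
Product: 8 2-geranyl-5-methoxy-1,3-bis(methoxymethoxy)-4-prenylbenzene, via aryllithium 7 (not isolated)
Conditions: n-BuLi (1.2 equiv), TMEDA (1.2 equiv), THF, −20 to 0 °C; then CuI (10 mol %), 6 (1.3 equiv), −78 °C to rt
Reagents that add atoms: none
Why: the second directed ortho-metalation takes one of the two equivalent ring positions between a methoxymethoxy and the methoxy group (complex-induced, expected to be faster than removal of the benzylic–allylic protons), and SN2 alkylation installs the prenyl group.

Step 4
Reactants: 8 2-geranyl-5-methoxy-1,3-bis(methoxymethoxy)-4-prenylbenzene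
Product: 9 2-geranyl-5-methoxy-4-prenylbenzene-1,3-diol
Conditions: HCl (2 M in MeOH), 0 °C to rt, short reaction time; NaHCO3 quench
Reagents that add atoms: none
Why: acid-catalysed transacetalisation to methanol frees both phenols, and low temperature with short exposure should keep the ortho-allyl phenols from closing to chromans.

Step 5
Reactants: 9 2-geranyl-5-methoxy-4-prenylbenzene-1,3-diol
Product: 10 2-geranyl-3-hydroxy-5-methoxy-6-prenyl-1,4-benzoquinone
Conditions: (KSO3)2NO (2.5 equiv), KH2PO4 buffer, acetone–H2O, 0 °C to rt
Reagents that add atoms: potassium nitrosodisulfonate, [K+].[K+].[O]N(S(=O)(=O)[O-])S(=O)(=O)[O-]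
Why: Teuber oxidation: the phenoxyl radical of the hindered C1 hydroxyl is trapped at the only unsubstituted ring carbon, C4 (oxidation through the C4a hydroxyl gives the tautomeric ortho-quinone and hence the same product), so the carbonyls should arise at C1 and C4, the hydroxyl next to the geranyl group staying free and the C3 oxygen methylated.

Step 6
Reactants: 10 2-geranyl-3-hydroxy-5-methoxy-6-prenyl-1,4-benzoquinone
Product: 11 3-acetoxy-2-geranyl-5-methoxy-6-prenyl-1,4-benzoquinone
Conditions: Ac2O (1.5 equiv), pyridine (2 equiv), CH2Cl2, 0 °C
Reagents that add atoms: acetic anhydride, CC(=O)OC(C)=O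
Why: O-acylation of the acidic quinone enol; the acetoxy group makes C4a=C8a the more electron-poor double bond of the quinone, keeps that oxygen from chelating, and can be removed from the tertiary C4a oxygen at the end.

Step 7
Reactants: 11 3-acetoxy-2-geranyl-5-methoxy-6-prenyl-1,4-benzoquinone; 12 (E)-β-ocimene
Product: 15 4a-O-acetyl derivative of CNP0323114.1, via Diels–Alder adduct 13 (not isolated), via 4-O-trimethylsilyl ether 14 (not isolated)
Conditions: Sc(OTf)3 (10 mol %), 2,6-bis[(4S)-4-isopropyl-4,5-dihydrooxazol-2-yl]pyridine (12 mol %), 4 Å MS, 12 (2 equiv), CH2Cl2, −20 °C to rt; then Me2S (5 equiv), 2,6-di-tert-butyl-4-methylpyridine (0.3 equiv), Me3SiOTf (2 equiv), −78 to −20 °C; then 1 M citric acid, THF, 0 °C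
Reagents that add atoms: none
Why: Proposed new method: the chiral scandium complex should hold 11 by the C3 methoxy oxygen and the C4 carbonyl, so that the acetoxy-bearing C4a=C8a bond (the C2=C3 bond stays a deactivated vinylogous ester) adds the diene of 12 in an endo [4+2] cycloaddition that closes ring A, with C8a as the β-carbon taking the unsubstituted terminus C8 and C4a taking C5. The suprafacial addition sets C8a and C4a cis, the endo mode with the (E)-diene places C1′ on C5 cis to C4, and the ligand selects the quinone face, so these three centres and their absolute sense arise together in 13. Me3SiOTf then silylates the C4 carbonyl oxygen, the C2′=C3′ alkene attacks C4 in a 5-exo Prins closure of ring B from the face that its short tether can reach (C4–O cis to C4a–O), and the tertiary C3′ cation is taken by the C3 ether oxygen in a five-membered closure of ring C, after which Me2S removes the methyl group from the oxonium ion. C2′ is fixed by this capture: the silyloxy group, the largest group on C4 and unable to accept a proton in an ene pathway, turns the CMe2 terminus toward C3, and a cation of the other orientation has no oxygen within reach and should revert by retro-Prins cleavage, so both should funnel to 14. The closest known reactions are the Lewis-acid Diels–Alder, carbonyl-ene and etherification sequence of 2-hydroxy-1,4-benzoquinones with (E)-β-ocimene, catalytic asymmetric Diels–Alder reactions of two-point-binding quinones and α′-oxygenated enones with pybox and bis(oxazoline) complexes, silyl triflate Prins cyclisations ended by oxygen, and demethylative cyclisations of methyl ethers onto cations. The step needs site, regio-, endo and facial selectivity in the cycloaddition and oxygen capture over elimination in the cation step; the acetoxy/methoxy differentiation, the two-point binding, the stage-wise temperature and the hindered base that stops proton-initiated cyclisation of the geranyl and prenyl chains should secure these.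

Step 8
Reactants: 15 4a-O-acetyl derivative of CNP0323114.1
Product: 16 CNP0323114.1
Conditions: K2CO3 (0.3 equiv), MeOH, 0 °C to rt
Reagents that add atoms: none
Why: methanolysis of the tertiary acetate, helped by acyl transfer to the neighbouring cis C4 hydroxyl, frees the C4a hydroxyl; catalytic carbonate at low temperature should spare the vinylogous ester and avoid retro-aldol opening.

**Compound list**

1 | 5-methoxyresorcinol (5-methoxybenzene-1,3-diol) | COc1cc(O)cc(O)c1 | starting material
2 | 1-methoxy-3,5-bis(methoxymethoxy)benzene | COCOc1cc(OC)cc(OCOC)c1 | intermediate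
3 | geranyl bromide ((2E)-1-bromo-3,7-dimethylocta-2,6-diene) | CC(C)=CCC/C(C)=C/CBr | starting material
4 | 4-methoxy-2,6-bis(methoxymethoxy)phenyllithium (not isolated) | COCOc1cc(OC)cc(OCOC)c1[Li] | intermediate
5 | 2-geranyl-5-methoxy-1,3-bis(methoxymethoxy)benzene | COCOc1cc(OC)cc(OCOC)c1C/C=C(\C)CCC=C(C)C | intermediate
6 | prenyl bromide (1-bromo-3-methylbut-2-ene) | CC(C)=CCBr | starting material
7 | 3-geranyl-6-methoxy-2,4-bis(methoxymethoxy)phenyllithium (not isolated) | COCOc1c([Li])c(OC)cc(OCOC)c1C/C=C(\C)CCC=C(C)C | intermediate
8 | 2-geranyl-5-methoxy-1,3-bis(methoxymethoxy)-4-prenylbenzene | COCOc1c(CC=C(C)C)c(OC)cc(OCOC)c1C/C=C(\C)CCC=C(C)C | intermediate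
9 | 2-geranyl-5-methoxy-4-prenylbenzene-1,3-diol | Oc1c(CC=C(C)C)c(OC)cc(O)c1C/C=C(\C)CCC=C(C)C | intermediate
10 | 2-geranyl-3-hydroxy-5-methoxy-6-prenyl-1,4-benzoquinone (C1 and C4 carbonyls, C3–OMe, C4a–OH) | O=C1C(CC=C(C)C)=C(OC)C(=O)C(O)=C1C/C=C(\C)CCC=C(C)C | intermediate
11 | 3-acetoxy-2-geranyl-5-methoxy-6-prenyl-1,4-benzoquinone (C4a–OAc) | O=C1C(CC=C(C)C)=C(OC)C(=O)C(OC(C)=O)=C1C/C=C(\C)CCC=C(C)C | intermediate
12 | (E)-β-ocimene ((3E)-3,7-dimethylocta-1,3,6-triene; commercial E-enriched material, the Z isomer is inert as a diene) | C=C/C(C)=C/CC=C(C)C | starting material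
13 | cis-fused Diels–Alder adduct: 4a-acetoxy-8a-geranyl-3-methoxy-6-methyl-2,5-diprenyl-4a,5,8,8a-tetrahydronaphthalene-1,4-dione; acetoxy cis to geranyl, H-5 cis to acetoxy; C4a, C5, C8a as in 16 (not isolated) | CC(C)=CCC/C(C)=C/C[C@]12CC=C(C)[C@H](CC=C(C)C)[C@]2(OC(C)=O)C(=O)C(OC)=C(CC=C(C)C)C1=O | intermediate
14 | 4-O-trimethylsilyl ether of 15, configuration of 16 (not isolated) | CC(C)=CCC/C(C)=C/C[C@]12CC=C(C)[C@@H]3C[C@@H]4C(C)(C)OC(=C(CC=C(C)C)C1=O)[C@]4(O[Si](C)(C)C)[C@@]32OC(C)=O | intermediate
15 | 4a-O-acetyl derivative of CNP0323114.1, rings A–D closed, configuration of 16 | CC(C)=CCC/C(C)=C/C[C@]12CC=C(C)[C@@H]3C[C@@H]4C(C)(C)OC(=C(CC=C(C)C)C1=O)[C@]4(O)[C@@]32OC(C)=O | intermediate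
16 | CNP0323114.1: tetracycle of rings A–D with C4 R, C4a R, C5 S, C8a R, C2′ S; C4 and C4a hydroxyls cis, geranyl cis to the C4a hydroxyl | CC(C)=CCC/C(C)=C/C[C@]12CC=C(C)[C@@H]3C[C@@H]4C(C)(C)OC(=C(CC=C(C)C)C1=O)[C@]4(O)[C@@]32O | target

Total step count: 8. Longest linear sequence: 8 steps (from 5-methoxyresorcinol).

**Steps most likely to fail, with fallbacks**

1. Step 7 (Proposed new method). The cycloaddition at the tetrasubstituted C4a=C8a bond may be slow or poorly controlled in site, orientation or facial sense by the chiral complex, and the tertiary cation may be lost by elimination instead of ether closure. The fallback uses known reactions, stoichiometric chirality and separated stages; it sets out from 10 and returns at 16. Compound 10 would be esterified with (S)-methoxy(phenyl)acetic acid (DCC, DMAP) to the quinone ester F1. The cycloaddition with 12 would be run under the achiral complex Eu(fod)3 (fod = 6,6,7,7,8,8,8-heptafluoro-2,2-dimethyloctane-3,5-dionate) in toluene at 45 °C, as is known for hydroxyquinones and ocimene. The diastereomeric adducts would be separated by chromatography or crystallisation to give the adduct F2 with the ring configuration of 13. The vinylogous methyl ester would be hydrolysed with 1 M HCl in THF to the free enol F3. Rings B and C would then be closed on the aluminium enolate with Me2AlCl in CH2Cl2 (−78 to 0 °C), a proton-free carbonyl-ene/Prins closure with oxygen capture, to the tetracyclic ester F4. Methanolysis (K2CO3, MeOH) would give 16.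

2. Step 3. Removal of the benzylic–allylic protons of the geranyl CH2 may compete with ring metalation, or metalation at the hindered position may stay incomplete. The fallback sets out from 5 and returns at 9. The acetals of 5 would be cleaved (HCl, MeOH) to the symmetric diol F5. One of its two equivalent phenols would be etherified with methyl 2-methylbut-3-en-2-yl carbonate and Pd(PPh3)4 to the 1,1-dimethylallyl ether F6. Heating (PhNEt2, 160 °C) should bring about aromatic Claisen rearrangement to the free ortho position, delivering the prenyl group with allylic inversion and giving 9.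

3. Step 5. The radical oxidant may attack the side-chain alkenes, or oxidation of the hindered phenol may stay incomplete. The fallback sets out from 8 and returns at 10. A third directed metalation of 8 at its last ring hydrogen (n-BuLi, TMEDA), then B(OMe)3 and H2O2/NaOH, would give the phenol F7. Acetal cleavage (HCl, MeOH) would give the hydroxyhydroquinone F8, which air or Ag2O should oxidise to 10 without a radical oxidant.

**Further compounds**

F1 | step 7 | 2-geranyl-5-methoxy-6-prenyl-3-[(S)-methoxy(phenyl)acetoxy]-1,4-benzoquinone | O=C1C(CC=C(C)C)=C(OC)C(=O)C(OC(=O)[C@@H](OC)c2ccccc2)=C1C/C=C(\C)CCC=C(C)C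
F2 | step 7 | (S)-methoxy(phenyl)acetate analogue of adduct 13, ring configuration of 13 | CC(C)=CCC/C(C)=C/C[C@]12CC=C(C)[C@H](CC=C(C)C)[C@]2(OC(=O)[C@@H](OC)c3ccccc3)C(=O)C(OC)=C(CC=C(C)C)C1=O
F3 | step 7 | 3-enol (3-hydroxy-2-en-1,4-dione) obtained from F2 by hydrolysis of the methyl enol ether, ring configuration of 13 | CC(C)=CCC/C(C)=C/C[C@]12CC=C(C)[C@H](CC=C(C)C)[C@]2(OC(=O)[C@@H](OC)c3ccccc3)C(=O)C(O)=C(CC=C(C)C)C1=O
F4 | step 7 | 4a-O-[(S)-methoxy(phenyl)acetyl] derivative of 16, configuration of 16 | CC(C)=CCC/C(C)=C/C[C@]12CC=C(C)[C@@H]3C[C@@H]4C(C)(C)OC(=C(CC=C(C)C)C1=O)[C@]4(O)[C@@]32OC(=O)[C@@H](OC)c5ccccc5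
F5 | step 3 | 2-geranyl-5-methoxybenzene-1,3-diol | Oc1cc(OC)cc(O)c1C/C=C(\C)CCC=C(C)C
F6 | step 3 | 2-geranyl-5-methoxy-3-[(2-methylbut-3-en-2-yl)oxy]phenol | C=CC(C)(C)Oc1cc(OC)cc(O)c1C/C=C(\C)CCC=C(C)C
F7 | step 5 | 3-geranyl-6-methoxy-2,4-bis(methoxymethoxy)-5-prenylphenol | COCOc1c(O)c(OC)c(CC=C(C)C)c(OCOC)c1C/C=C(\C)CCC=C(C)C
F8 | step 5 | 3-geranyl-6-methoxy-5-prenylbenzene-1,2,4-triol | Oc1c(O)c(OC)c(CC=C(C)C)c(O)c1C/C=C(\C)CCC=C(C)C
A1 | direct plan | 2-geranylphloroglucinol | CC(C)=CCC/C(C)=C/Cc1c(O)cc(O)cc1O
A2 | direct plan | 2-geranyl-2-(7-methyl-3-oxooct-6-en-1-yl)cyclohexane-1,3,5-trione | O=C1CC(=O)CC(=O)C1(C/C=C(\C)CCC=C(C)C)CCC(=O)CCC=C(C)C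
A3 | direct plan | (4aR,5R,8aS)-8a-geranyl-4a-hydroxy-5-prenyldecalin-1,3,6-trione | CC(C)=CCC/C(C)=C/C[C@]12CCC(=O)[C@H](CC=C(C)C)[C@]2(O)CC(=O)CC1=O
A4 | direct plan | 8a-geranyl-3,4a-dihydroxy-6-methyl-2,5-diprenyl-4a,5,8,8a-tetrahydronaphthalene-1,4-dione (enolised 1,3,4-trione) | CC(C)=CCC/C(C)=C/C[C@]12CC=C(C)[C@H](CC=C(C)C)[C@]2(O)C(=O)C(O)=C(CC=C(C)C)C1=O
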